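The data are simulated with made-up constants, noise included.

The reading at 2.0 min lies 40.0 s beyond the last reading of either earlier run, so you are extrapolating, and the first job is to see which given numbers need care.

| setting | gamma | theta | flask |
|---|---|---|---|
| starting material | 7.4 mM | 16 mM | 11 mM |
| solid reagent | 33 mM | 33 mM | 33.0 mM |
| remark | run made earlier | run made earlier |  |
| time |  |  | 2.0 min |

| run | time / s | product / % | starting material / % |
|---|---|---|---|
| gamma | 10.0 | 0.4 | 100.3 |
| gamma | 15.0 | 0.4 | 98.9 |
| gamma | 25.0 | 1.5 | 99.1 |
| gamma | 40.0 | 1.9 | 97.5 |
| gamma | 60.0 | 4.0 | 96.9 |
| gamma | 80.0 | 5.1 | 95.5 |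
| theta | 10.0 | 0.3 | 100.2 |
| theta | 15.0 | 0.2 | 99.9 |
| theta | 25.0 | 0.6 | 99.2 |
| theta | 40.0 | 1.2 | 97.9 |
| theta | 60.0 | 3.2 | 97.3 |
| theta | 80.0 | 4.3 | 95.7 |

(scatter of a reading: 0.3 percentage points)

- at 2.0 min, what has stopped the reaction, if anything has (for what has run out or reacted, a solid counts together with what of it has only dissolved) (it is still moving / the partner has run out first / forward and back rates have come level / all of the starting material has reacted)
- product at 2.0 min, in percent of the starting material charged

- the analysis behind the earlier runs scatters by 0.3 percentage points, standard deviation
- at the start none of the solid reagent is in solution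
- a reading or a percentage of product counts all its forms, free or not
- the reaction counts as stopped when no species that holds the starting material changes by six tenths of a point or more over the second half of the time

The charge of starting material moves little. From 7.4 mM to 16 mM, product at 80.0 s reads 5.1 % and 4.3 %, a gap of 0.8 percentage points with a scatter of 0.3 points on each reading. Percentages that shift this little with the charge read as roughly first order in starting material, so I pool both runs. Both used the same solid reagent charge, so they say nothing about it.

Two numbers remain. One is the lifetime of the starting material, the time the pooled climb from 40.0 s to 80.0 s would take to turn over the whole charge: 21.2 min. The other is the lag on that line, 20.3 s. A scatter-sized error at one end of the climb moves the answer by 0.75 points, and a lag wrong by 10.0 s moves it by 0.79 points.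

Time after the lag divided by the lifetime gives 7.85 %, with 4.7 points gained over the second half, so I expect the flask still moving.

The forecast, finding “no sign of levelling”, says it is still moving, with 8.2 % (6.8 % to 10.2 %), a little above my figure.

The flask gives 6.44 %, and it is still moving, which is 1.4 points lower than my figure. Left ten times as long, it stands at 10.6 %. At 1.00 min the lifetime gives 3.12 % against 3.25 %, so the gap opens later. Read over the second half, the lifetime is 31.3 min, longer than 21.2 min. Watch those later readings.

    crystals ⇌ product, rate k1*(cs1 - [product]) while solid is left; crystals form when [product] > cs1 (solubility = 9.50 mM, k = 0.250 s⁻¹)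
    starting material + partner ⇌ product (K = 70.0 M⁻¹, k = 0.920 M⁻¹ s⁻¹)
    solid reagent ⇌ partner, rate k3*(cs3 - [partner]) while solid is left; crystals form when [partner] > cs3 (solubility = 1.70 mM, k = 0.0290 s⁻¹)

For the same flask read at 30 s, the lifetime gives 0.763 %. The computed result is 1.25 %.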